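**Plan**
- Retrosynthetic cuts: first the C3–O ester bond, which releases an (R)-4-(angeloyloxy)hex-2-ynoic acid (the Z-enoate comes from semi-hydrogenation). Next C8–C9 of ring B, by a pinacol transform, to a 1,6-dialdehyde. Then C7–isopropenyl, C9–C10, C5–C6 and C4–CH3, back to an (R)-4-silyloxycyclohexenone.
- Enabling feature: C8 and C9 are adjacent cis secondary carbinols in ring B. They are the retron of a reductive coupling between a formyl group on C10 of ring A and the formyl group that ends the C6–C7–C8 arm on C5.
- Forward order: ring A is bought as the enone and substituted at C4 and C5, then C9 is added on C10, then C7 and C8 are built on the arm. Ring B is closed by SmI2. The side chain, made separately, is esterified to O3 and semi-hydrogenated.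
- Stereochemistry: C3 comes from the starting enone. C4 is set anti to the silyloxy group (cuprate) and C5 anti to the C4 methyl (allylation). C10 is set by axial protonation and equilibration, C7 by an (S)-BINAP–Rh catalyst, and C8/C9 by samarium chelation on the α face. C4′ comes from (R)-pent-1-yn-3-ol; the two Z alkenes come from angelic acid and from syn hydrogenation.

Key step: step 13

Remark (assumption): enone 1 is treated as a purchasable enantiopure building block. Atoms carry eremophilane numbers throughout (ring A = C1–C5 and C10; ring B = C5–C10). α/β refer to the faces of the final decalin (C5 methyl = β), also for the monocyclic intermediates.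

**Route**

Step 1
Reactants: 1 (R)-4-(tert-butyldimethylsilyloxy)cyclohex-2-en-1-one
Product: 2 (R)-4-(tert-butyldimethylsilyloxy)-2-iodocyclohex-2-en-1-one
Conditions: I2, pyridine, CH2Cl2, 0 °C → rt
Reagents that add atoms: iodine, II
Why: α-Iodination of an enone by pyridine addition, iodination of the enolate and elimination (Baylis–Hillman-type pathway) is standard for 4-silyloxycyclohexenones and leaves C3 untouched.

Step 2
Reactants: 2 (R)-4-(tert-butyldimethylsilyloxy)-2-iodocyclohex-2-en-1-one
Product: 3 (R)-4-(tert-butyldimethylsilyloxy)-2-methylcyclohex-2-en-1-one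
Conditions: Me4Sn, Pd2(dba)3 (cat.), AsPh3, CuI (cat.), NMP, 70 °C
Reagents that add atoms: tetramethylstannane, C[Sn](C)(C)C
Why: Stille coupling of a 2-iodoenone (oxidative addition to zerovalent palladium, methyl transfer from tin, reductive elimination) should install the future C5 methyl without touching the silyl ether.

Step 3
Reactants: 3 (R)-4-(tert-butyldimethylsilyloxy)-2-methylcyclohex-2-en-1-one
Product: 5 (2R,3R,4R)-2-allyl-4-(tert-butyldimethylsilyloxy)-2,3-dimethylcyclohexan-1-one, via lithium enolate 4 (not isolated)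
Conditions: Me2CuLi (from MeLi and CuI), Et2O, −78 → −30 °C; then allyl bromide, HMPA, THF, −30 → 0 °C
Reagents that add atoms: Me2CuLi (lithium dimethylcuprate), [Li+].C[Cu-]C; allyl bromide, C=CCBr
Why: Gilman conjugate addition should place the methyl at C4 anti to the C3 silyloxy group (4β), and the regiodefined tetrasubstituted enolate should then be allylated at C5 anti to the pseudoaxial C4 methyl (C6 on the α face, C5 methyl β), the usual outcome of conjugate addition–alkylation of 2-methylcyclohexenones.

Step 4
Reactants: 5 (2R,3R,4R)-2-allyl-4-(tert-butyldimethylsilyloxy)-2,3-dimethylcyclohexan-1-one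
Product: 6 C10 methoxymethylidene enol ether of 5 (E/Z mixture)
Conditions: Ph3P(CH2OMe)Cl, KHMDS, THF, 0 → 45 °C
Reagents that add atoms: (methoxymethyl)triphenylphosphonium chloride, COC[P+](c1ccccc1)(c1ccccc1)c1ccccc1.[Cl-]
Why: Wittig methoxymethylenation with an unstabilised ylide is a reliable one-carbon homologation of α-quaternary cyclohexanones and brings in C9; no stereocentre is formed.

Step 5
Reactants: 6 C10 methoxymethylidene enol ether of 5
Product: 8 [(1R,2S,3R,4R)-2-allyl-4-(tert-butyldimethylsilyloxy)-2,3-dimethylcyclohexyl]methanol (10β-CH2OH), via aldehyde 7 (not isolated)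
Conditions: 0.5 M aq. HCl–THF, 0 °C → rt; crude aldehyde: K2CO3, MeOH, rt; then NaBH4, 0 °C
Reagents that add atoms: water, O
Why: Enol-ether hydrolysis protonates C10 from the α face (axial, anti to the axial C5 methyl), brief base equilibration funnels any epimer to the equatorial 10β-formyl compound, and NaBH4 reduction then fixes C10 as the hydroxymethyl compound.

Step 6
Reactants: 8 [(1R,2S,3R,4R)-2-allyl-4-(tert-butyldimethylsilyloxy)-2,3-dimethylcyclohexyl]methanol
Product: 9 pivalate of 8 (C9–OPiv)
Conditions: PivCl, pyridine, DMAP (cat.), CH2Cl2, 0 °C → rt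
Reagents that add atoms: pivaloyl chloride, CC(C)(C)C(=O)Cl
Why: Acylation of the primary alcohol gives an ester that should survive the nitro chemistry and is removed later by the hydride that reduces the C8 acid.

Step 7
Reactants: 9 pivalate of 8
Product: 11 C7 aldehyde (2-oxoethyl arm on C5), via ozonide 10 (not isolated)
Conditions: O3, CH2Cl2, −78 °C; then PPh3, −78 °C → rt
Reagents that add atoms: ozone, [O-][O+]=O
Why: Ozonolysis with reductive work-up cleaves the only alkene present to the aldehyde; the silyl ether and pivalate are inert.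

Step 8
Reactants: 11 C7 aldehyde
Product: 13 (E)-nitroalkene (C7=C8–NO2), via nitro alcohol 12 (not isolated)
Conditions: MeNO2, Et3N (cat.), rt; then MsCl, Et3N, CH2Cl2, 0 °C
Reagents that add atoms: nitromethane, C[N+](=O)[O-]
Why: Henry addition followed by mesylation and E1cB elimination is the standard route from an aliphatic aldehyde to the thermodynamically preferred E-nitroalkene; C8 enters here.

Step 9
Reactants: 13 (E)-nitroalkene
Product: 14 (7S)-nitroalkane (isopropenyl on C7, nitromethyl C8)
Conditions: K[CH2=C(CH3)BF3], [Rh(cod)2]BF4 (cat.), (S)-BINAP, dioxane–H2O (10:1), 80 °C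
Reagents that add atoms: potassium isopropenyltrifluoroborate, [K+].C=C(C)[B-](F)(F)F
Why: In this Hayashi–Miyaura rhodium-catalysed asymmetric 1,4-addition of an alkenylboron reagent to a nitroalkene, the (S)-BINAP complex should deliver isopropenyl to the Re face of C7 (7S) under catalyst control, since the nearest resident centre (quaternary C5) is one methylene away.

Step 10
Reactants: 14 (7S)-nitroalkane
Product: 15 (7S)-carboxylic acid (C8 = CO2H)
Conditions: NaNO2, AcOH, DMSO, 35 °C
Reagents that add atoms: NaNO2 (sodium nitrite), [Na+].[O-]N=O; water, O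
Why: The nitrite-mediated Nef-type oxidation of a primary nitroalkane to the acid (through the nitrolic acid) runs under weakly acidic conditions that do not enolise C7, and the acid is far less prone to epimerisation or alkene conjugation than the aldehyde.

Step 11
Reactants: 15 (7S)-carboxylic acid
Product: 16 (7S)-1,6-diol (C8–OH and C9–OH)
Conditions: LiAlH4, THF, 0 °C → rt
Reagents that add atoms: none
Why: Hydride reduction converts the acid to the primary alcohol and cleaves the pivalate in the same operation; the silyl ether and the isolated alkene are inert.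

Step 12
Reactants: 16 (7S)-1,6-diol
Product: 17 (7S)-dialdehyde (formyl on C10 and on C7), used at once
Conditions: Dess–Martin periodinane, NaHCO3, CH2Cl2, 0 °C → rt
Reagents that add atoms: none
Why: Buffered Dess–Martin oxidation of both primary alcohols is neutral enough to leave the α-branched, β,γ-unsaturated C7 centre intact, and a seven-membered lactol is too slow to form to divert the second oxidation.

Step 13
Reactants: 17 (7S)-dialdehyde
Product: 18 3α-(tert-butyldimethylsilyloxy)eremophil-11-ene-8α,9α-diol
Conditions: SmI2 (0.1 M in THF), t-BuOH, THF, −78 °C → rt, slow addition of 17; aq. NH4Cl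
Reagents that add atoms: none
Why: One electron from divalent samarium turns a formyl group into a ketyl, which adds to the carbon of the second, samarium-coordinated formyl group; a second electron and protonation give the diol, the closest known reaction type being the SmI2 pinacol cyclisation of 1,6-dialdehydes to cis-cyclohexane-1,2-diols. Ring B closes in a 6-exo-trig mode through a chair fused trans to ring A, with the C7 isopropenyl group equatorial. C8 and C9 come out cis to each other because both oxygens stay bound to trivalent samarium while the C–C bond forms. They come out on the α face because the other cis arrangement would put the C9 oxygen axial and syn to the axial C5 methyl, so the expected result is 9α-equatorial and 8α-axial. The step needs cyclisation to outrun intermolecular coupling, simple reduction and ketyl addition to the isopropenyl group: the quaternary C5 and the trans-diequatorial arms on ring A hold the formyl groups close, slow addition keeps 17 dilute, and without HMPA the unactivated alkene stays inert. The medium is not basic, so C7 next to the formyl group should not epimerise.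

Step 14
Reactants: 18 3α-(tert-butyldimethylsilyloxy)eremophil-11-ene-8α,9α-diol
Product: 19 8α,9α-acetonide of 18
Conditions: 2,2-dimethoxypropane, PPTS (cat.), CH2Cl2, rt
Reagents that add atoms: 2,2-dimethoxypropane, COC(C)(C)OC
Why: Acid-catalysed transketalisation closes a dioxolane readily on a cis (axial/equatorial) 1,2-diol and masks both hydroxyls for the acylation at O3.

Step 15
Reactants: 19 8α,9α-acetonide of 18
Product: 20 3α-alcohol (acetonide retained)
Conditions: Bu4NF, THF, rt → 45 °C
Reagents that add atoms: none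
Why: Fluoride-driven desilylation frees only the C3 hydroxyl; the acetonide and the alkene are stable to it.

Step 16
Reactants: 21 angelic acid; 22 (R)-pent-1-yn-3-ol
Product: 24 (R)-pent-1-yn-3-yl angelate, via mixed anhydride 23 (not isolated)
Conditions: 2,4,6-trichlorobenzoyl chloride, Et3N, toluene, rt; then 22, 75 °C
Reagents that add atoms: none
Why: Yamaguchi mixed-anhydride esterification run without DMAP avoids the nucleophile-induced Z-to-E isomerisation of the angeloyl group, and acylation at oxygen retains the carbinol configuration.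

Step 17
Reactants: 24 (R)-pent-1-yn-3-yl angelate
Product: 26 (R)-4-(angeloyloxy)hex-2-ynoic acid, via lithium acetylide 25 (not isolated)
Conditions: LiHMDS, THF, −78 °C; then CO2 (gas), −78 → 0 °C; aq. HCl
Reagents that add atoms: carbon dioxide, O=C=O
Why: The terminal alkyne C–H is the kinetically most acidic site, so a hindered amide base at −78 °C should give the acetylide without touching the hindered unsaturated ester, and carboxylation with CO2 gives the ynoic acid.

Step 18
Reactants: 20 3α-alcohol; 26 (R)-4-(angeloyloxy)hex-2-ynoic acid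
Product: 27 3α-O-[(R)-4-(angeloyloxy)hex-2-ynoyl] ester of 20
Conditions: DCC, DMAP (cat.), CH2Cl2, −20 → 0 °C
Reagents that add atoms: none
Why: Steglich esterification of the equatorial C3 alcohol at low temperature with little DMAP limits conjugate addition to the ynoate and proceeds with retention at C3 and C4′.

Step 19
Reactants: 27 ynoate ester
Product: 28 (Z)-enoate acetonide
Conditions: H2 (1 atm), Pd/CaCO3 poisoned with Pb(OAc)2 (Lindlar catalyst), quinoline, EtOAc, rt
Reagents that add atoms: none
Why: Lindlar semi-hydrogenation adds one equivalent of H2 syn to the alkyne to give the Z-enoate, while the 1,1-disubstituted isopropenyl and trisubstituted angeloyl alkenes are not reduced on the poisoned catalyst.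

Step 20
Reactants: 28 (Z)-enoate acetonide
Product: 29 target, 3α-[(Z,4R)-4-(angeloyloxy)hex-2-enoyloxy]eremophil-11-ene-8α,9α-diol
Conditions: AcOH–H2O–THF (3:1:1), 45 °C
Reagents that add atoms: none
Why: Mild aqueous acid hydrolyses the acetonide while both esters, the Z alkenes and the isopropenyl group should tolerate it.

**Compound list**
1 | (R)-4-(tert-butyldimethylsilyloxy)cyclohex-2-en-1-one | O=C1C=C[C@H](O[Si](C)(C)C(C)(C)C)CC1 | starting material
2 | (R)-4-(tert-butyldimethylsilyloxy)-2-iodocyclohex-2-en-1-one | O=C1C(I)=C[C@H](O[Si](C)(C)C(C)(C)C)CC1 | intermediate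
3 | (R)-4-(tert-butyldimethylsilyloxy)-2-methylcyclohex-2-en-1-one | CC1=C[C@H](O[Si](C)(C)C(C)(C)C)CCC1=O | intermediate
4 | lithium enolate of (3R,4R)-4-(tert-butyldimethylsilyloxy)-2,3-dimethylcyclohexan-1-one (C5=C10 enolate, 3α-OTBS, 4β-methyl; not isolated) | [Li]OC1=C(C)[C@@H](C)[C@H](O[Si](C)(C)C(C)(C)C)CC1 | intermediate
5 | (2R,3R,4R)-2-allyl-4-(tert-butyldimethylsilyloxy)-2,3-dimethylcyclohexan-1-one (C10 ketone; 3α-OTBS, 4β-methyl, 5β-methyl, 5α-allyl) | C=CC[C@]1(C)[C@@H](C)[C@H](O[Si](C)(C)C(C)(C)C)CCC1=O | intermediate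
6 | C10 methoxymethylidene enol ether of 5 (E/Z mixture; 3α-OTBS, 4β-methyl, 5β-methyl, 5α-allyl) | C=CC[C@]1(C)[C@@H](C)[C@H](O[Si](C)(C)C(C)(C)C)CCC1=COC | intermediate
7 | (1R,2R,3R,4R)-2-allyl-4-(tert-butyldimethylsilyloxy)-2,3-dimethylcyclohexane-1-carbaldehyde (10β-formyl, 10α-H; not isolated) | C=CC[C@]1(C)[C@@H](C)[C@H](O[Si](C)(C)C(C)(C)C)CC[C@H]1C=O | intermediate
8 | [(1R,2S,3R,4R)-2-allyl-4-(tert-butyldimethylsilyloxy)-2,3-dimethylcyclohexyl]methanol (10β-CH2OH) | C=CC[C@]1(C)[C@@H](C)[C@H](O[Si](C)(C)C(C)(C)C)CC[C@H]1CO | intermediate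
9 | pivalate of 8 (3α-OTBS, 4β-methyl, 5β-methyl, 5α-allyl, 10β-CH2OPiv) | C=CC[C@]1(C)[C@@H](C)[C@H](O[Si](C)(C)C(C)(C)C)CC[C@H]1COC(=O)C(C)(C)C | intermediate
10 | secondary ozonide of 9 (3-substituted 1,2,4-trioxolane, epimers at the acetal carbon; not isolated) | C1(OOCO1)C[C@]2(C)[C@@H](C)[C@H](O[Si](C)(C)C(C)(C)C)CC[C@H]2COC(=O)C(C)(C)C | intermediate
11 | C7 aldehyde (5α-(2-oxoethyl), 10β-CH2OPiv, 3α-OTBS) | O=CC[C@]1(C)[C@@H](C)[C@H](O[Si](C)(C)C(C)(C)C)CC[C@H]1COC(=O)C(C)(C)C | intermediate
12 | nitro alcohol from 11 (C7 carbinol epimers, C8 nitromethyl; not isolated) | [O-][N+](=O)CC(O)C[C@]1(C)[C@@H](C)[C@H](O[Si](C)(C)C(C)(C)C)CC[C@H]1COC(=O)C(C)(C)C | intermediate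
13 | (E)-nitroalkene (C7=C8–NO2; 10β-CH2OPiv, 3α-OTBS) | [O-][N+](=O)/C=C/C[C@]1(C)[C@@H](C)[C@H](O[Si](C)(C)C(C)(C)C)CC[C@H]1COC(=O)C(C)(C)C | intermediate
14 | (7S)-nitroalkane (7-isopropenyl, C8 nitromethyl; 10β-CH2OPiv, 3α-OTBS) | C=C(C)[C@@H](C[N+](=O)[O-])C[C@]1(C)[C@@H](C)[C@H](O[Si](C)(C)C(C)(C)C)CC[C@H]1COC(=O)C(C)(C)C | intermediate
15 | (7S)-carboxylic acid (C8 = CO2H, 7-isopropenyl; 10β-CH2OPiv, 3α-OTBS) | C=C(C)[C@@H](C(=O)O)C[C@]1(C)[C@@H](C)[C@H](O[Si](C)(C)C(C)(C)C)CC[C@H]1COC(=O)C(C)(C)C | intermediate
16 | (7S)-1,6-diol (C8–OH, C9–OH, 7-isopropenyl, 3α-OTBS) | C=C(C)[C@@H](CO)C[C@]1(C)[C@@H](C)[C@H](O[Si](C)(C)C(C)(C)C)CC[C@H]1CO | intermediate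
17 | (7S)-dialdehyde (10β-formyl on ring A; 2-formyl-3-methylbut-3-enyl arm on C5; 3α-OTBS) | C=C(C)[C@@H](C=O)C[C@]1(C)[C@@H](C)[C@H](O[Si](C)(C)C(C)(C)C)CC[C@H]1C=O | intermediate
18 | 3α-(tert-butyldimethylsilyloxy)eremophil-11-ene-8α,9α-diol (4β,5β-dimethyl, 7α-isopropenyl, 10α-H) | C=C(C)[C@@H]1C[C@]2(C)[C@@H](C)[C@H](O[Si](C)(C)C(C)(C)C)CC[C@H]2[C@H](O)[C@@H]1O | intermediate
19 | 8α,9α-O-isopropylidene derivative of 18 | C=C(C)[C@@H]1C[C@]2(C)[C@@H](C)[C@H](O[Si](C)(C)C(C)(C)C)CC[C@H]2[C@@H]3OC(C)(C)O[C@H]13 | intermediate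
20 | 8α,9α-O-isopropylidene-eremophil-11-ene-3α,8α,9α-triol (free 3α-OH) | C=C(C)[C@@H]1C[C@]2(C)[C@@H](C)[C@H](O)CC[C@H]2[C@@H]3OC(C)(C)O[C@H]13 | intermediate
21 | angelic acid, (Z)-2-methylbut-2-enoic acid | C/C=C(/C)C(=O)O | starting material
22 | (R)-pent-1-yn-3-ol | C#C[C@@H](CC)O | starting material
23 | angelic 2,4,6-trichlorobenzoic mixed anhydride (not isolated) | C/C=C(/C)C(=O)OC(=O)c1c(Cl)cc(Cl)cc1Cl | intermediate
24 | (R)-pent-1-yn-3-yl (Z)-2-methylbut-2-enoate | C#C[C@@H](CC)OC(=O)/C(C)=C\C | intermediate
25 | lithium acetylide of 24 (not isolated) | [Li]C#C[C@@H](CC)OC(=O)/C(C)=C\C | intermediate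
26 | (R)-4-{[(Z)-2-methylbut-2-enoyl]oxy}hex-2-ynoic acid | OC(=O)C#C[C@@H](CC)OC(=O)/C(C)=C\C | intermediate
27 | 3α-O-[(R)-4-(angeloyloxy)hex-2-ynoyl] ester of 20 | C=C(C)[C@@H]1C[C@]2(C)[C@@H](C)[C@H](OC(=O)C#C[C@@H](CC)OC(=O)/C(C)=C\C)CC[C@H]2[C@@H]3OC(C)(C)O[C@H]13 | intermediate
28 | 3α-O-[(Z,4R)-4-(angeloyloxy)hex-2-enoyl] ester of 20 | C=C(C)[C@@H]1C[C@]2(C)[C@@H](C)[C@H](OC(=O)/C=C\[C@@H](CC)OC(=O)/C(C)=C\C)CC[C@H]2[C@@H]3OC(C)(C)O[C@H]13 | intermediate
29 | 3α-[(Z,4R)-4-(angeloyloxy)hex-2-enoyloxy]eremophil-11-ene-8α,9α-diol (CNP0382739.1) | C=C(C)[C@@H]1C[C@]2(C)[C@@H](C)[C@H](OC(=O)/C=C\[C@@H](CC)OC(=O)/C(C)=C\C)CC[C@H]2[C@H](O)[C@@H]1O | target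

**Step count and risks**
Total: 20 steps. Longest linear sequence: 18 steps (steps 1–15, then 18–20); the side-chain acid takes steps 16–17.

Steps most likely to fail:

1. Step 13. What may go wrong: loss of cis or facial selectivity in the ketyl addition (a trans diol or the β-face cis diol), or reduction of the formyl groups without coupling. Fallback, setting out from 17 and returning at 18: the same C8–C9 bond would be made by an N-heterocyclic-carbene-catalysed intramolecular benzoin reaction (3-benzyl-5-(2-hydroxyethyl)-4-methylthiazolium chloride, Et3N, t-BuOH, 50 °C). The acyl-anion equivalent should form at the less hindered C8 formyl group and add to the C9 formyl group, and the reversible addition should settle on the product with equatorial 9α-hydroxyl and equatorial C7 isopropenyl, the 8-oxo-9α-hydroxy ketol F1. Reduction of F1 with LiBH(s-Bu)3 (THF, −78 °C) along the equatorial trajectory should then give the axial 8α-alcohol, which is diol 18; the two carbinol centres are thus set one at a time.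

2. Step 9. What may go wrong: insufficient catalyst control at C7, or slow transmetalation and insertion with the aliphatic nitroalkene, allowing its decomposition in the hot aqueous medium. Fallback, setting out from 9 and returning at 16: hydroboration–oxidation of the allyl group (9-BBN, THF; then NaBO3) would give the primary alcohol F2, and Dess–Martin oxidation the aldehyde F3. An enantioselective enamine α-alkenylation would then put the isopropenyl group directly on C7 to give the (7S)-α-isopropenyl aldehyde F4. Its reagents are isopropenyl(phenyl)iodonium triflate, CuBr (cat.) and 5-benzyl-2-tert-butyl-3-methylimidazolidin-4-one trichloroacetate (cat., antipode chosen for 7S). LiAlH4 then reduces the formyl group and cleaves the pivalate to give diol 16, so the nitro group and its oxidation are avoided altogether.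

3. Step 3. What may go wrong: poor facial selectivity in the allylation of enolate 4 (in the reactive conformer the C3 silyloxy group is axial on the face of attack), together with proton transfer or O-allylation. Fallback, setting out from 3 and returning at 5: after the same cuprate addition, enolate 4 would be trapped on oxygen with allyl chloroformate to give the allyl enol carbonate F5. Pd2(dba)3 with (S)-t-Bu-PHOX (THF, rt) would then carry out a Tsuji-type decarboxylative asymmetric allylic alkylation. The ligand antipode is the one that gives (S)-2-allyl-2-methylcyclohexanone in the parent system, so it reinforces the substrate bias and leads to ketone 5.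

Further compounds
F1 | step 13 | 8-oxo-9α-hydroxy ketol (3α-OTBS, 7α-isopropenyl, trans-fused) | C=C(C)[C@@H]1C[C@]2(C)[C@@H](C)[C@H](O[Si](C)(C)C(C)(C)C)CC[C@H]2[C@H](O)C1=O
F2 | step 9 | primary alcohol from hydroboration of 9 (3-hydroxypropyl arm on C5, 10β-CH2OPiv, 3α-OTBS) | OCCC[C@]1(C)[C@@H](C)[C@H](O[Si](C)(C)C(C)(C)C)CC[C@H]1COC(=O)C(C)(C)C
F3 | step 9 | aldehyde from F2 (3-oxopropyl arm on C5) | O=CCC[C@]1(C)[C@@H](C)[C@H](O[Si](C)(C)C(C)(C)C)CC[C@H]1COC(=O)C(C)(C)C
F4 | step 9 | (7S)-α-isopropenyl aldehyde (C8 formyl, 10β-CH2OPiv, 3α-OTBS) | C=C(C)[C@@H](C=O)C[C@]1(C)[C@@H](C)[C@H](O[Si](C)(C)C(C)(C)C)CC[C@H]1COC(=O)C(C)(C)C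
F5 | step 3 | allyl enol carbonate of the C5=C10 enolate (3α-OTBS, 4β-methyl) | C=CCOC(=O)OC1=C(C)[C@@H](C)[C@H](O[Si](C)(C)C(C)(C)C)CC1
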